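## Structural features

The target is a biflavonoid. C3 of a naringenin-type flavanone (ring A with 5,7-hydroxyls, pyranone ring C, a 4-hydroxyphenyl ring B on C2) is bonded to C8 of a luteolin flavone, and the luteolin 7-oxygen is a hydrogen sulfate. The only stereocentres are C2 (R) and C3 (S) of ring C. They are adjacent, carry their aryl groups trans, and C3 is also α to the C4 ketone. The C3–C8 bond joins an sp3 carbon to an aromatic carbon flanked by the luteolin ring oxygen and the sulfated 7-oxygen, so it is very crowded. Three groups are fragile: the aryl sulfate monoester (acid), the flavanone (base opens ring C by retro-oxa-Michael reaction and scrambles C2 and C3), and the luteolin C2=C3 bond and C4 ketone under reduction. The real difficulty is to make the hindered C3–C8 link together with two contiguous stereocentres in one absolute sense, and to place a single sulfate among seven phenolic oxygens. The key step uses the fact that ring C consists of a four-atom unit O1–C8a–C4a–C4, which is an ortho-quinone methide of ring A, and a two-atom unit C2–C3, which is an E-stilbene. In that stilbene the para-phenol on the C2 aryl group pushes electron density to C3, and the luteolin ring is already attached to C3 while that carbon is still sp2.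

## Logic of the disconnections

**20 ⇒ 18 (through 19).** The bonds cut are the O–CH2 bonds of two benzyl ethers and of one benzyl carbonate, the two O–C bonds of the ketal on luteolin ring B, and the O–CH2 bond of the trichloroethyl sulfate ester. All of them fall to palladium-catalysed hydrogenolysis near neutrality, the one medium in which the aryl sulfate and the flavanone are both safe. The gain is that 18 is neutral and chromatographable. The demand is that one reductive operation must spare the C4 ketone, the luteolin C2=C3 bond and the benzylic O1–C2 bond.

**18 ⇒ 17 ⇒ 16.** The C4 carbonyl is taken back to a C4 methylene through the C4 alcohol. The ring-forming step delivers CH2 at C4, and the ring A oxygens on C5, C7 and C8a make that C–H the most hydridic in the molecule. The gain is that C3 is not enolisable until the last two steps. The demand is hydride abstraction at C4 and not at C2, capture of the cation by water before it loses H3, and a non-basic alcohol oxidation.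

**16 ⇒ 15.** The carbonate O–C(=O) bond is cut. The ring B phenol has to be free for ring formation but would steer the oxidant to C2. An acyl cap makes ring B electron-poor and leaves in the final hydrogenolysis. The demand is acylation of this phenol next to the chelated luteolin 5-OH.

**15 ⇒ 9 + 12 (through 13 and 14).** C3–C4 and O1–C2 are cut. This opens ring C into two fragments of similar size and removes both stereocentres at once. The hindered C3–C8 bond becomes an ordinary aryl–vinyl bond in 9. The forward step must control regiochemistry (oxygen to the carbon bearing the hydroxyphenyl ring), absolute configuration at C3, the trans relationship, and chemoselectivity against self-reaction of 13.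

**12 ⇒ 11 ⇒ 10.** The benzylic C–OH is taken back to the aldehyde and two benzyl O–C bonds are cut. The aldehyde holds one ortho-hydroxyl in a hydrogen bond, which is what allows exactly two of three phenols to be alkylated. The demand is a reduction that stops at the alcohol, since 12 ionises easily.

**9 ⇒ 8 ⇒ 7.** The O–Si bond of the stilbene phenol and the O7–S bond of the sulfate diester are cut. In 7 the 5-OH is chelated to the C4 carbonyl, so O7 is the only nucleophilic phenol and needs no further differentiation. The demand is a silyl cleavage that leaves the sulfate diester alone.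

**7 ⇒ 6.** Two O–CH2OMe bonds are cut. The acetals are needed only to carry ring A through iodination and coupling. The demand is acid mild enough for the aryl silyl ether, the ketal and the electron-rich alkene.

**6 ⇒ 4 + 5.** The C8–vinyl bond is cut. This gives an aryl iodide and a commercial styrene, and the E geometry comes from the coupling itself. The demand is oxidative addition at a di-ortho-substituted, electron-rich carbon.

**4 ⇒ 3 ⇒ 2 ⇒ 1.** The C8–I bond, two O–CH2OMe bonds and the ketal on ring B are cut. The catechol is the only site that can form a five-membered ketal. With both ring A oxygens alkylated, electrophiles go to C8 and not to C6. The demand is regiocontrol in the iodination.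

## Other disconnections considered

**Alternative 1:** The cut is at C8–C8a and C6–C7 of luteolin ring A. Ring A would be grown on flavan C3 from siloxyalkyne A1 and 3-ethoxycyclobut-2-enone A2 by a Danheiser benzannulation.

- Forward step: heating would open A2 to a vinylketene, which adds to the alkyne of A1 by [2+2] addition. A 4π opening and a 6π closure would then give A3, with a free phenol at C8a, a silyl ether at O7 and an ethyl ether at O5.
- In favour: the crowded C3–C8 bond exists as a slim sp3–sp bond before the ring is built, and the regiochemistry follows from the mechanism. The three ring A oxygens are born differentiated, so O7 could be unmasked alone. On that point, and on precedent for the reaction type, this alternative is better than the chosen plan.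
- Against: the step makes no stereocentre, so C2, C3 and the C4 silyloxy centre need their own asymmetric synthesis of A1. A3 still lacks the luteolin pyranone ring and ring B. The O5 ethyl ether would need a boron halide late, next to benzyl ethers.
- Comparison: in structure it closes one carbocycle, against ring C plus both stereocentres in the chosen step. In mechanism it is the more secure of the two. In step economy it is clearly longer and linear.

**Alternative 2:** The cut is at C4a–C4, C4–C3 and O1–C2 of the luteolin pyranone ring.

- Forward step: iodophenol A4, alkyne A5 and one carbonyl carbon would combine in a carbonylative Sonogashira coupling under PdCl2(PPh3)2 with a secondary amine. A 6-endo oxa-Michael closure would then give A6.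
- In favour: three bonds form convergently by a known reaction type. The closure uses one of two equivalent hydroxyls and leaves the other free exactly at O7, so no protecting group is needed there. The endgame from A6 would be sulfation and hydrogenolysis only. On both points it is better than the chosen plan.
- Against: A4 already contains the flavanone with both stereocentres and the crowded C3–aryl bond, so the central problem is moved and not solved. Amine base and heat threaten C3 (α to the ketone) and C2 (retro-oxa-Michael opening). Mono-iodination of the symmetric ring and 5-exo closure to an aurone are further selectivity issues.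
- Comparison: in structure it builds a ring that the chosen plan buys with luteolin. In mechanism it is well precedented but on a base-sensitive substrate. In step economy the endgame is shorter, but the total would be longer once a route to A4 is counted.

**Alternative 3:** The cut is at C4a–C5 of luteolin ring A.

- Forward step: base would convert the pyranone β-keto ester A7 into the extended dienolate running from C8 through C8a and C4a to the pyranone carbonyl. Attack of C4a on the ester, loss of methanol and enolisation would give A8 with free 5-OH and 7-OH.
- In favour: it is a polyketide-like folding driven by aromatisation and needs no transition metal. It ends in a 5,7-diol in which only O7 is nucleophilic. On this point it is the equal of the chosen plan, which reaches the same situation in 7.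
- Against: the most acidic position of A7 is the methylene between ketone and ester, not C8, so the reacting carbanion needs a second deprotonation. C4a of a 4-pyranone is a weak nucleophile, and the pyranone can be opened by alkoxide. A7 is a long, sensitive chain on a flavan whose stereocentres must be made beforehand.
- Comparison: in structure it forms one bond and one ring and no stereocentre. In mechanism it is no more secure than the chosen key step. In step economy it is longer.

Key step: step 10

**Remarks on the chemistry**

- Configuration check: the target is (2R,3S) with the aryl groups trans. Chroman 15 has the same spatial arrangement and the same descriptors. Alcohol 17 is formally (2R,3R) only because the C4 oxygen changes the ranking at C3.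
- Precursor design: luteolin ring B is carried as the benzophenone ketal and the 5-OH is left free. A 5,3',4'-tribenzyl ether with only O7 open cannot be reached selectively from luteolin, because O7 is its most reactive phenol. The styryl phenol is carried as a silyl ether, not an acetate, so that it can be released with fluoride next to the sulfate diester. The sulfate diester is in place before the stilbene meets the acid catalyst, so O7 cannot add to the alkene. Alcohol 12 is made fresh and fed slowly.
- Assumption: the sense of induction of the acid with this substrate pair cannot be deduced from precedent. The TRIP enantiomer that leads to the drawn chroman is to be assigned by a test reaction.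
- Assumption: the target is drawn as the free hydrogen sulfate. The route delivers the ammonium salt 19, which is protonated on a cation-exchange resin and handled cold.

## Steps

**Step 1**
Reactants: 1 luteolin
Product: 2 luteolin 3',4'-O-diphenylmethylene ketal (5,7-dihydroxy-2-(2,2-diphenyl-1,3-benzodioxol-5-yl)chromen-4-one)
Conditions: Ph2CCl2 (1.5 equiv), Ph2O, 175 °C
Reagents that add atoms: dichlorodiphenylmethane, ClC(Cl)(c1ccccc1)c1ccccc1
Why: Ketalisation of a catechol with a geminal dichloride (double substitution); only the vicinal 3',4'-pair can close the five-membered dioxole, so the 5- and 7-hydroxyls stay free, and the ketal is removable by hydrogenolysis.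

**Step 2**
Reactants: 2 ketal diol
Product: 3 5,7-bis(methoxymethoxy)-2-(2,2-diphenyl-1,3-benzodioxol-5-yl)chromen-4-one
Conditions: NaH (2.5 equiv), MOMCl (2.5 equiv), DMF, 0 °C to rt
Reagents that add atoms: chloromethyl methyl ether, COCCl
Why: Williamson-type O-alkylation; NaH also deprotonates the chelated 5-OH, so both ring A phenols become acetal ethers, and alkylation of O5 is what directs the next electrophile to C8.

**Step 3**
Reactants: 3 bis-MOM ether
Product: 4 8-iodo-5,7-bis(methoxymethoxy)-2-(2,2-diphenyl-1,3-benzodioxol-5-yl)chromen-4-one
Conditions: BnMe3N·ICl2 (1.2 equiv), CaCO3, CH2Cl2/MeOH, rt, dark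
Reagents that add atoms: benzyltrimethylammonium dichloroiodate, C[N+](C)(C)Cc1ccccc1.Cl[I-]Cl
Why: Electrophilic aromatic iodination; in 5,7-di-O-alkylflavones C8 (para to O5, with one acetal neighbour) is the reactive site, while C6 lies between two MOM groups and ring B is deactivated by the pyranone. CaCO3 takes up the HCl, so the acetals and the ketal should survive.

**Step 4**
Reactants: 4 8-iodide; 5 4-(tert-butyldimethylsilyloxy)styrene
Product: 6 (E)-8-[4-(tert-butyldimethylsilyloxy)styryl]-5,7-bis(methoxymethoxy)-2-(2,2-diphenyl-1,3-benzodioxol-5-yl)chromen-4-one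
Conditions: Pd(OAc)2 (5 mol %), P(o-tol)3 (15 mol %), Et3N, DMF, 90 °C
Reagents that add atoms: none
Why: Mizoroki–Heck reaction; oxidative addition of the C8–I bond to zerovalent palladium, syn insertion of the styrene with the aryl group going to the terminal carbon, and syn β-hydride elimination give the E-stilbene. Triethylamine does not attack the aryl silyl ether or the acetals.

**Step 5**
Reactants: 6 bis-MOM stilbene
Product: 7 (E)-8-[4-(tert-butyldimethylsilyloxy)styryl]-5,7-dihydroxy-2-(2,2-diphenyl-1,3-benzodioxol-5-yl)chromen-4-one
Conditions: NaHSO4·SiO2, CH2Cl2, rt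
Reagents that add atoms: none
Why: Acid-catalysed acetal hydrolysis on a solid acid, a method selective for phenolic MOM ethers; the departing phenols are acidic and good leaving groups, while the aryl silyl ether and the diaryl ketal should be inert to this weak heterogeneous acid in dichloromethane.

**Step 6**
Reactants: 7 5,7-diol
Product: 8 (E)-8-[4-(tert-butyldimethylsilyloxy)styryl]-5-hydroxy-4-oxo-2-(2,2-diphenyl-1,3-benzodioxol-5-yl)chromen-7-yl 2,2,2-trichloroethyl sulfate
Conditions: Cl3CCH2OSO2Cl (1.2 equiv), Et3N (1.3 equiv), DMAP (0.2 equiv), THF, 0 °C to rt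
Reagents that add atoms: 2,2,2-trichloroethyl chlorosulfate, ClS(=O)(=O)OCC(Cl)(Cl)Cl
Why: Sulfation by substitution at sulfur of a chlorosulfate; the 5-OH is locked in a hydrogen bond to the C4 carbonyl and is far less nucleophilic, so the neutral sulfate diester should form at O7 only.

**Step 7**
Reactants: 8 silyl ether sulfate diester
Product: 9 (E)-5-hydroxy-8-(4-hydroxystyryl)-4-oxo-2-(2,2-diphenyl-1,3-benzodioxol-5-yl)chromen-7-yl 2,2,2-trichloroethyl sulfate
Conditions: KHF2 (2 equiv), MeOH/THF, rt
Reagents that add atoms: none
Why: Fluoride-mediated desilylation; KHF2 cleaves phenolic silyl ethers at room temperature in a weakly acidic medium, which avoids the basic nucleophiles that could attack sulfur or the trichloroethyl group.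

**Step 8**
Reactants: 10 2,4,6-trihydroxybenzaldehyde
Product: 11 2,4-bis(benzyloxy)-6-hydroxybenzaldehyde
Conditions: BnBr (2.1 equiv), K2CO3 (2.2 equiv), DMF, 0 °C to rt
Reagents that add atoms: benzyl bromide, BrCc1ccccc1
Why: Williamson etherification; the 4-OH and one ortho-OH are alkylated, and the last ortho-OH is held by a hydrogen bond to the aldehyde and is much less acidic, so the reaction should stop at the dibenzyl ether.

**Step 9**
Reactants: 11 dibenzyl aldehyde
Product: 12 3,5-bis(benzyloxy)-2-(hydroxymethyl)phenol
Conditions: NaBH4, THF/MeOH, 0 °C; pH 7 buffer; used at once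
Reagents that add atoms: none
Why: Hydride reduction of an aldehyde; low temperature and a neutral work-up keep the electron-rich benzylic alcohol from losing water, which would lead to over-reduction or self-condensation.

**Step 10**
Reactants: 9 stilbene phenol; 12 2-hydroxybenzyl alcohol
Product: 15 (2R,3S)-trans-5,7-bis(benzyloxy)-2-(4-hydroxyphenyl)chroman bonded at C3 to C8 of the luteolin unit of 9, via ortho-quinone methide 13 (not isolated), via para-quinone methide adduct 14 (not isolated)
Conditions: TRIP (10 mol %, the enantiomer that gives (2R,3S)-15), 5 Å MS, CH2Cl2, 0 °C, 12 (2.5 equiv) added over 12 h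
Reagents that add atoms: none
Why: Proposed new method: the phosphoric acid protonates the benzylic hydroxyl of 12 and, after loss of water, holds ortho-quinone methide 13 by a hydrogen bond from P–OH to its carbonyl oxygen, while the phosphoryl oxygen accepts a hydrogen bond from the 4-hydroxyl of 9, whose alkene then reacts as a vinylogous enol. The alkene carbon next to the luteolin ring (future C3) adds to the unsubstituted methylene of 13 (future C4) to give para-quinone methide 14, and the ring A phenol closes ring C by a 6-exo-trig oxa-1,6-addition onto the exocyclic carbon of 14 (future C2), so the whole is a stepwise formal [4+2] annulation. The closest known reaction type is the chiral phosphoric acid catalysed [4+2] cycloaddition of in situ ortho-quinone methides with ortho-hydroxystyrenes, 3-vinylindoles or enamides; an unsubstituted quinone methide methylene and a 1,2-diaryl alkene with a para-hydroxyl donor lie outside it. C3 is the only stereocentre formed in the C–C bond-forming step, and it is set by the catalyst, which offers one face of the hydrogen-bonded stilbene to 13 inside the pocket of its 2,4,6-triisopropylphenyl groups. C2 is set in the ring closure under control of C3: the E geometry and the equatorial preference of both aryl groups lead to the 2,3-trans chroman, and because the closure is reversible through 14 under the acid, any cis isomer can drain to trans without touching C3. The required regiochemistry is secured because the hydrogen-bonded 4-hydroxyphenyl ring stabilises positive charge at C2 far better than the luteolin ring, which is twisted out of conjugation by its two ortho substituents and carries the pyranone carbonyl and the sulfate diester. Chemoselectivity against self-condensation of electron-rich 12 and 13 is sought by slow addition, so that 13 always meets an excess of 9, and the capped luteolin 7-oxygen cannot add to the activated alkene.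

**Step 11**
Reactants: 15 chroman phenol
Product: 16 benzyl carbonate of 15 at the ring B 4-oxygen
Conditions: CbzCl (1.1 equiv), pyridine, CH2Cl2, 0 °C
Reagents that add atoms: benzyl chloroformate, O=C(Cl)OCc1ccccc1
Why: O-acylation with a chloroformate; the carbonate masks the phenol and makes ring B electron-poor, so C2–H is not hydridic in the next step. The chelated luteolin 5-OH reacts far more slowly, and a carbonate formed there would leave in the last step anyway.

**Step 12**
Reactants: 16 carbonate
Product: 17 4-hydroxy derivative of 16 (C2 and C3 unchanged; C4 configuration not controlled)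
Conditions: DDQ (1.5 equiv), CH2Cl2/H2O (20:1), 0 °C to rt
Reagents that add atoms: water, O
Why: Benzylic oxidation by hydride abstraction with DDQ, the known way to functionalise C4 of 5,7-dialkoxyflavans; the C4 cation is stabilised by the oxygens on C5, C7 and C8a and is captured by water. The new C4 centre is erased in the next step.

**Step 13**
Reactants: 17 benzylic alcohol
Product: 18 (2R,3S)-5,7-bis(benzyloxy)-2-[4-(benzyloxycarbonyloxy)phenyl]chroman-4-one bonded at C3 to C8 of the luteolin unit of 9
Conditions: Dess–Martin periodinane (1.3 equiv), CH2Cl2, rt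
Reagents that add atoms: none
Why: Dess–Martin oxidation of a secondary benzylic alcohol to the ketone without base, so C3 (now α to the carbonyl) and C2 are not exposed to enolisation or ring opening; the trans arrangement is also the more stable one.

**Step 14**
Reactants: 18 protected biflavonoid
Product: 20 target (2R,3S)-5,7-dihydroxy-2-(4-hydroxyphenyl)-3-(luteolin-8-yl)chroman-4-one with the luteolin 7-oxygen as hydrogen sulfate, via ammonium salt 19 (not isolated)
Conditions: H2 (1 atm), 10% Pd/C, HCO2NH4, THF/MeOH, rt; then Dowex 50WX8 (H+ form), MeOH/H2O, 0 °C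
Reagents that add atoms: none
Why: Catalytic hydrogenolysis combined with transfer hydrogenolysis; Pd/C with ammonium formate cleaves the trichloroethyl ester by reductive fragmentation and, under hydrogen, the benzyl ethers, the benzyl carbonate and the diaryl ketal. The medium stays near neutral, so the sulfate monoester, the flavanone stereocentres and the flavone alkene should survive; cation exchange gives the acid form.

## Compound list

1 | luteolin | O=c1cc(-c2ccc(O)c(O)c2)oc2cc(O)cc(O)c12 | starting material
2 | luteolin 3',4'-O-diphenylmethylene ketal | O=c1cc(-c2ccc3OC(c4ccccc4)(c4ccccc4)Oc3c2)oc2cc(O)cc(O)c12 | intermediate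
3 | 5,7-bis(methoxymethyl) ether of 2 | O=c1cc(-c2ccc3OC(c4ccccc4)(c4ccccc4)Oc3c2)oc2cc(OCOC)cc(OCOC)c12 | intermediate
4 | 8-iodo derivative of 3 | O=c1cc(-c2ccc3OC(c4ccccc4)(c4ccccc4)Oc3c2)oc2c(I)c(OCOC)cc(OCOC)c12 | intermediate
5 | 4-(tert-butyldimethylsilyloxy)styrene | C=Cc1ccc(O[Si](C)(C)C(C)(C)C)cc1 | starting material
6 | (E)-8-[4-(tert-butyldimethylsilyloxy)styryl] derivative of 3 | CC(C)(C)[Si](C)(C)Oc1ccc(/C=C/c2c(OCOC)cc(OCOC)c3c(=O)cc(-c4ccc5OC(c6ccccc6)(c6ccccc6)Oc5c4)oc23)cc1 | intermediate
7 | 5,7-diol from 6 | CC(C)(C)[Si](C)(C)Oc1ccc(/C=C/c2c(O)cc(O)c3c(=O)cc(-c4ccc5OC(c6ccccc6)(c6ccccc6)Oc5c4)oc23)cc1 | intermediate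
8 | 7-O-(2,2,2-trichloroethyl) sulfate of 7 | CC(C)(C)[Si](C)(C)Oc1ccc(/C=C/c2c(OS(=O)(=O)OCC(Cl)(Cl)Cl)cc(O)c3c(=O)cc(-c4ccc5OC(c6ccccc6)(c6ccccc6)Oc5c4)oc23)cc1 | intermediate
9 | (E)-8-(4-hydroxystyryl)-5-hydroxy-3',4'-O-diphenylmethylene-luteolin 7-O-(2,2,2-trichloroethyl) sulfate | Oc1ccc(/C=C/c2c(OS(=O)(=O)OCC(Cl)(Cl)Cl)cc(O)c3c(=O)cc(-c4ccc5OC(c6ccccc6)(c6ccccc6)Oc5c4)oc23)cc1 | intermediate
10 | 2,4,6-trihydroxybenzaldehyde | O=Cc1c(O)cc(O)cc1O | starting material
11 | 2,4-bis(benzyloxy)-6-hydroxybenzaldehyde | O=Cc1c(O)cc(OCc2ccccc2)cc1OCc1ccccc1 | intermediate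
12 | 3,5-bis(benzyloxy)-2-(hydroxymethyl)phenol | OCc1c(O)cc(OCc2ccccc2)cc1OCc1ccccc1 | intermediate
13 | 3,5-bis(benzyloxy)-6-methylenecyclohexa-2,4-dien-1-one (ortho-quinone methide) | C=C1C(=O)C=C(OCc2ccccc2)C=C1OCc1ccccc1 | intermediate (not isolated)
14 | para-quinone methide adduct, R at the future C3 | O=C1C=CC(=C[C@@H](Cc2c(O)cc(OCc3ccccc3)cc2OCc2ccccc2)c2c(OS(=O)(=O)OCC(Cl)(Cl)Cl)cc(O)c3c(=O)cc(-c4ccc5OC(c6ccccc6)(c6ccccc6)Oc5c4)oc23)C=C1 | intermediate (not isolated)
15 | (2R,3S)-trans-chroman from 9 and 12 | C1c2c(OCc3ccccc3)cc(OCc3ccccc3)cc2O[C@@H](c2ccc(O)cc2)[C@@H]1c1c(OS(=O)(=O)OCC(Cl)(Cl)Cl)cc(O)c2c(=O)cc(-c3ccc4OC(c5ccccc5)(c5ccccc5)Oc4c3)oc12 | intermediate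
16 | ring B benzyl carbonate of 15 | C1c2c(OCc3ccccc3)cc(OCc3ccccc3)cc2O[C@@H](c2ccc(OC(=O)OCc3ccccc3)cc2)[C@@H]1c1c(OS(=O)(=O)OCC(Cl)(Cl)Cl)cc(O)c2c(=O)cc(-c3ccc4OC(c5ccccc5)(c5ccccc5)Oc4c3)oc12 | intermediate
17 | 4-hydroxy derivative of 16, mixture at C4 | OC1c2c(OCc3ccccc3)cc(OCc3ccccc3)cc2O[C@@H](c2ccc(OC(=O)OCc3ccccc3)cc2)[C@@H]1c1c(OS(=O)(=O)OCC(Cl)(Cl)Cl)cc(O)c2c(=O)cc(-c3ccc4OC(c5ccccc5)(c5ccccc5)Oc4c3)oc12 | intermediate
18 | (2R,3S)-flavanone, fully protected | O=C1c2c(OCc3ccccc3)cc(OCc3ccccc3)cc2O[C@@H](c2ccc(OC(=O)OCc3ccccc3)cc2)[C@@H]1c1c(OS(=O)(=O)OCC(Cl)(Cl)Cl)cc(O)c2c(=O)cc(-c3ccc4OC(c5ccccc5)(c5ccccc5)Oc4c3)oc12 | intermediate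
19 | ammonium salt of the target sulfate | [NH4+].O=C1c2c(O)cc(O)cc2O[C@@H](c2ccc(O)cc2)[C@@H]1c1c(OS(=O)(=O)[O-])cc(O)c2c(=O)cc(-c3ccc(O)c(O)c3)oc12 | intermediate (not isolated)
20 | CNP0314990.1, (2R,3S)-naringenin-(3→8)-luteolin 7-O-hydrogen sulfate | O=C1c2c(O)cc(O)cc2O[C@@H](c2ccc(O)cc2)[C@@H]1c1c(OS(=O)(=O)O)cc(O)c2c(=O)cc(-c3ccc(O)c(O)c3)oc12 | target

## Step count and least certain steps

Total: 14 steps. Longest linear sequence: 12 steps (steps 1–7 and 10–14, from luteolin); steps 8–9 form the two-step side branch.

**Step 10 (key step, the one marked as a new method).**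
- Most likely to go wrong: Friedel–Crafts self-condensation of 13 with its own electron-rich precursor may outrun addition to the hindered, twisted alkene of 9. Facial discrimination may be weak, because the hydrogen-bond donor of 9 is remote from the reacting carbon and the electrophilic carbon of 13 carries no substituent. The phenol ring of 9 may also be C-alkylated ortho to its hydroxyl.
- Fallback (known chemistry), from 9 and 12 back to 15: heat the two in toluene at 110 °C without acid. Thermal generation of the ortho-quinone methide and its inverse-electron-demand hetero-Diels–Alder addition to E-stilbenes is an established route to trans-2,3-diarylchromans. It would give the racemate, that is 15 together with its (2S,3R) enantiomer F1, and the enantiomers would be separated by preparative HPLC on a chiral stationary phase.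
- This fallback answers poor enantiocontrol; it does not cure low reactivity of the alkene.

**Step 12.**
- Most likely to go wrong: loss of H3 from the C4 cation, which would give a 3-aryl-2H-chromene and destroy C3, or hydride abstraction at C2.
- Fallback, from 16 back to 18: run the DDQ oxidation in CH2Cl2/MeOH so that methanol, a homogeneous trap in large excess, gives the 4-methoxy ether F2. A second DDQ treatment in wet CH2Cl2 then abstracts the remaining C4 hydride. Hydrolysis of the resulting oxocarbenium ion, or of the enol ether if H3 is lost at this stage, leads to 18 and by-passes 17 and the Dess–Martin step.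

**Step 5.**
- Most likely to go wrong: acid-promoted addition of the freed 7-hydroxyl across the electron-rich alkene, and partial loss of the silyl ether or the ketal.
- Fallback, from 4 back to 8: remove the acetals at the iodide stage with the same solid acid to give the 8-iodo-5,7-diol F3. Sulfate O7 as in step 6 to give the iodo sulfate diester F4, and couple F4 with 5 under the conditions of step 4.
- The price is that the sulfate diester meets hot triethylamine and palladium.

**Step 4.**
- Most likely to go wrong: slow oxidative addition at the di-ortho-substituted, electron-rich C8–I bond, leading to protodeiodination, and arylation at the internal alkene carbon.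
- Fallback, from 5 back to 6: cross-metathesis of 5 with vinylboronic acid pinacol ester (second-generation Grubbs catalyst, CH2Cl2, 40 °C) gives the (E)-styrylboronic pinacol ester F5. Suzuki–Miyaura coupling of F5 with 4 (Pd(OAc)2, SPhos, K3PO4, dioxane/H2O, 60 °C) gives 6. The alkene geometry and regiochemistry are then fixed before the coupling.

**Step 14.**
- Most likely to go wrong: incomplete hydrogenolysis of the diaryl ketal, over-reduction (luteolin C2=C3, C4 carbonyl, benzylic O1–C2), or hydrolysis of the sulfate during acid exchange.
- Fallback, from 18 back to 19: first cleave only the trichloroethyl ester with Zn and HCO2NH4 in MeOH/THF to give the protected ammonium sulfate F6. Then hydrogenolyse the benzyl-type groups and the ketal over Pd(OH)2/C under H2 in THF/MeOH.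

## Further compounds

F1 | step 10 | (2S,3R) enantiomer of 15 | C1c2c(OCc3ccccc3)cc(OCc3ccccc3)cc2O[C@H](c2ccc(O)cc2)[C@H]1c1c(OS(=O)(=O)OCC(Cl)(Cl)Cl)cc(O)c2c(=O)cc(-c3ccc4OC(c5ccccc5)(c5ccccc5)Oc4c3)oc12
F2 | step 12 | 4-methoxy derivative of 16, mixture at C4 | COC1c2c(OCc3ccccc3)cc(OCc3ccccc3)cc2O[C@@H](c2ccc(OC(=O)OCc3ccccc3)cc2)[C@@H]1c1c(OS(=O)(=O)OCC(Cl)(Cl)Cl)cc(O)c2c(=O)cc(-c3ccc4OC(c5ccccc5)(c5ccccc5)Oc4c3)oc12
F3 | step 5 | 8-iodo-5,7-dihydroxy-2-(2,2-diphenyl-1,3-benzodioxol-5-yl)chromen-4-one | O=c1cc(-c2ccc3OC(c4ccccc4)(c4ccccc4)Oc3c2)oc2c(I)c(O)cc(O)c12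
F4 | step 5 | 7-O-(2,2,2-trichloroethyl) sulfate of F3 | O=c1cc(-c2ccc3OC(c4ccccc4)(c4ccccc4)Oc3c2)oc2c(I)c(OS(=O)(=O)OCC(Cl)(Cl)Cl)cc(O)c12
F5 | step 4 | (E)-2-[4-(tert-butyldimethylsilyloxy)styryl]-4,4,5,5-tetramethyl-1,3,2-dioxaborolane | CC(C)(C)[Si](C)(C)Oc1ccc(/C=C/B2OC(C)(C)C(C)(C)O2)cc1
F6 | step 14 | ammonium salt of the sulfate monoester from 18, other protecting groups intact | [NH4+].O=C1c2c(OCc3ccccc3)cc(OCc3ccccc3)cc2O[C@@H](c2ccc(OC(=O)OCc3ccccc3)cc2)[C@@H]1c1c(OS(=O)(=O)[O-])cc(O)c2c(=O)cc(-c3ccc4OC(c5ccccc5)(c5ccccc5)Oc4c3)oc12
A1 | alternative 1 | flavan-4-ol silyl ether with a (triisopropylsilyloxy)ethynyl group at C3 | CC(C)(C)[Si](C)(C)O[C@H]1c2c(OCc3ccccc3)cc(OCc3ccccc3)cc2O[C@@H](c2ccc(OCc3ccccc3)cc2)[C@@H]1C#CO[Si](C(C)C)(C(C)C)C(C)C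
A2 | alternative 1 | 3-ethoxycyclobut-2-en-1-one | CCOC1=CC(=O)C1
A3 | alternative 1 | 3-(4-ethoxy-2-hydroxy-6-triisopropylsiloxyphenyl)flavan-4-ol silyl ether | CC(C)(C)[Si](C)(C)O[C@H]1c2c(OCc3ccccc3)cc(OCc3ccccc3)cc2O[C@@H](c2ccc(OCc3ccccc3)cc2)[C@@H]1c1c(O[Si](C(C)C)(C(C)C)C(C)C)cc(OCC)cc1O
A4 | alternative 2 | (2R,3S)-tri-O-benzylflavanone with a 4-benzyloxy-2,6-dihydroxy-3-iodophenyl group at C3 | O=C1c2c(OCc3ccccc3)cc(OCc3ccccc3)cc2O[C@@H](c2ccc(OCc3ccccc3)cc2)[C@@H]1c1c(O)cc(OCc2ccccc2)c(I)c1O
A5 | alternative 2 | 3,4-bis(benzyloxy)phenylacetylene | C#Cc1ccc(OCc2ccccc2)c(OCc2ccccc2)c1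
A6 | alternative 2 | hexa-O-benzyl (2R,3S)-biflavonoid with free luteolin 7-OH | O=C1c2c(OCc3ccccc3)cc(OCc3ccccc3)cc2O[C@@H](c2ccc(OCc3ccccc3)cc2)[C@@H]1c1c(O)cc(OCc2ccccc2)c2c(=O)cc(-c3ccc(OCc4ccccc4)c(OCc4ccccc4)c3)oc12
A7 | alternative 3 | methyl 4-(flavan-3-yl)-3-oxo-4-[6-(3,4-bis(benzyloxy)phenyl)-4-oxopyran-2-yl]butanoate, flavan as 4-O-silyl tri-O-benzyl ether | CC(C)(C)[Si](C)(C)O[C@H]1c2c(OCc3ccccc3)cc(OCc3ccccc3)cc2O[C@@H](c2ccc(OCc3ccccc3)cc2)[C@@H]1C(C(=O)CC(=O)OC)c1cc(=O)cc(-c2ccc(OCc3ccccc3)c(OCc3ccccc3)c2)o1
A8 | alternative 3 | 3-(3',4'-di-O-benzyl-luteolin-8-yl)flavan-4-ol silyl ether with free luteolin 5-OH and 7-OH | CC(C)(C)[Si](C)(C)O[C@H]1c2c(OCc3ccccc3)cc(OCc3ccccc3)cc2O[C@@H](c2ccc(OCc3ccccc3)cc2)[C@@H]1c1c(O)cc(O)c2c(=O)cc(-c3ccc(OCc4ccccc4)c(OCc4ccccc4)c3)oc12
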